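## Structural features

The target 21 is a 1-aryltetralin cyclolignan. Ring A is an arene (C4a, C5–H, C6–OMe, C7–OH, C8–OMe, C8a) fused through C4a–C8a to the saturated ring B (C1–C4). C1 carries a 4-hydroxy-3-methoxyphenyl (guaiacyl) ring, C2 and C3 each carry a hydroxymethyl group, and C4 is a benzylic CH2. The three stereocentres C1 (S), C2 (R) and C3 (R) are contiguous and all-trans. The fragile features are the two electron-rich free phenols, the doubly benzylic C1–H, and the 1,4-diol, whose oxygens can close a tetrahydrofuran onto a cationic C1. The real difficulty is C1: a crowded diarylmethine between the C8 methoxyl and the C2 stereocentre, which must be formed trans to C2 with the guaiacyl ring joined through the carbon para to its hydroxyl. The C2/C3 pair must be fixed in absolute terms before that. The key step exploits that C1 is bonded to two oxygen-activated arene carbons, C8a of ring A and C1′ of the guaiacyl ring, so C1 is an aldehyde carbon that can be arylated twice, first inside the molecule and then by an external phenol.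

## Logic of the disconnections

21 ⇒ 20. Only three O–acyl bonds are cut (two primary esters and one aryl ester at C7). The esters are there because the side-chain oxygens and the ring-A phenol must be inert while C1 is cationic; one kind of ester for all three allows a single unmasking. Nothing is gained in skeleton, but every polar, oxidisable function of the target is hidden. The forward step must cleave hindered esters without touching the doubly benzylic C1–H or oxidising the phenols.

20 ⇒ 16 + 17. The two aryl–C1 bonds are cut: C1–C1′ to the guaiacyl ring and C1–C8a to ring A. C1 sits between two arene carbons that are each activated by oxygen, which marks it as a carbonyl carbon and both arenes as C–H nucleophiles. The cut removes ring B, the C1 stereocentre and a whole aryl unit, leaving an open-chain aldehyde with two stereocentres and an unfunctionalised phenol. The forward step must arylate within the molecule before it arylates between molecules, take 17 at the carbon para to its hydroxyl, add it trans to the C2 substituent, and outrun enolisation of the aldehyde and proton loss from the C1 cation.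

16 ⇒ 15. The C1 carbonyl is traced back to a dimethyl acetal. The aldehyde has an epimerisable α-centre and a β-acyloxy leaving group and is the most fragile compound of the route, so it stays masked until just before use. The demand is a hydrolysis mild enough to leave C2 and the esters alone.

15 ⇒ 14 ⇒ 13. First the three O–acyl bonds are cut; then the two primary alcohols are traced back to one lactone (the C2 hydroxymethyl carbon as carbonyl, the C3 hydroxymethyl oxygen as ring oxygen). The lactone holds the two stereocentres in a five-membered ring in which the required trans arrangement is the thermodynamically preferred one, so the centre next to the carbonyl cannot drift the wrong way. The forward steps need a hydride reduction that spares the acetal and an exhaustive acylation that also reaches the hindered phenol.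

13 ⇒ 11 (through 12). The lactone carbonyl carbon is traced back to a nitromethyl carbon and the ring C–O bond to a free primary alcohol. The nitro group is wanted because it activates the preceding C–C bond construction. The forward step must oxidise a primary nitro group to the acid level without hydrolysing the acetal or the aryl ester.

11 ⇒ 5 + 9 (through 10). The C2–C3 bond (tetralin numbering), which joins the two stereocentres, is cut after the primary alcohol has been traced back to the aldehyde of 10. This divides the chain into an enolisable aldehyde and a nitroalkene, both achiral, and lets one catalytic conjugate addition set both centres. The demand is syn diastereoselectivity, high enantioselectivity, and reduction of the epimerisable aldehyde before isolation.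

9 ⇒ 6 + 7 (through 8). The C=C bond is cut by way of the β-nitro alcohol. This reduces the acceptor to two bulk chemicals. The forward steps need an addition and an E-selective dehydration that keep the acetal.

5 ⇒ 4 ⇒ 2 + 3, and 2 ⇒ 1. The Cα–Cβ bond of the propanal chain is cut after the double bond is put back, and the aryl O–acyl bond is cut last. This leads back to a cheap, lignin-derived benzaldehyde. The forward steps need a chemoselective reduction of the enal C=C and a phenol protecting group that lasts to the lactone stage.

## Other disconnections considered

Alternative 1: The cut passes through C2–C3 and C1–C8a. The mixed diester A1 holds a ferulate and a sinapate unit on one threo-1,2-diphenylethane-1,2-diyl tether, whichever enantiomer leads to the 1S series. FeCl3 or Ag2O would oxidise both phenols, the delocalised radicals would couple at C2–C3, and ring A would close onto the oxidised guaiacyl benzylic carbon (C1–C8a) to give the tethered trans-1-aryl-1,2-dihydronaphthalene dilactone A2.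
- In its favour: it is the biomimetic route; both phenols stay unprotected; the guaiacyl ring is attached through the correct carbon by construction; the whole carbon skeleton arises in one operation. On step economy and on guaiacyl regiochemistry it is the better plan.
- Equal: the trans C1/C2 relationship is set in both plans in the event that forms a bond at C1 next to an existing C2 centre.
- Against it here: a guaiacyl radical has a free C5, so coupling through ring carbon or phenolic oxygen competes with the C2–C3 mode, and the tether can bias but not exclude these paths. The closure must run in one direction (ring A as nucleophile), since the reverse gives a constitutional isomer. The absolute sense must be relayed from a remote tether through an eight-membered ring. A2 is at the wrong oxidation level, so C3=C4 must be hydrogenated with control of the new C3 centre and both esters reduced. Oxidants strong enough to start the cascade can also consume the electron-rich product.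
- Comparison: the chosen plan gives up the short cascade for closed-shell polar steps whose selectivities can each be argued separately, and it sets C2 and C3 catalytically instead of by a late hydrogenation.

Alternative 2: The cut removes C1–C2 and C3–C4 in a formal retro-[4+2] sense. Irradiation of the ortho-methylbenzophenone A3 near 365 nm would move a methyl hydrogen to the excited carbonyl oxygen. The photoenol of A3 would then add dimenthyl fumarate A4 (the enantiomer that favours the 1R adduct) across C1/C4 to give the 1-hydroxy-1-aryltetralin diester A5, with the hydroxyl cis to the C2 ester.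
- In its favour: two C–C bonds, ring B and three stereocentres arise in one step from two easily made partners. The 2,3-trans relationship follows from the fumarate geometry, which is at least as secure as the catalytic control of the chosen plan. Both aryl rings are placed without regiochemical ambiguity. Convergence and step count would be better.
- Against it here: C1 emerges as a tertiary benzylic alcohol, and to reach 21 the hydroxyl must be replaced by hydrogen on the same face (cis to the C2 substituent). Ionic reduction through the diarylmethyl cation would be expected to deliver hydride trans to the C2 group and so give the 1,2-cis aryl isomer, and hydrogenolysis offers no dependable retention. The C1 problem is therefore postponed, not solved. Menthyl esters control facial selectivity weakly without a chelating Lewis acid, which is hard to combine with the photochemical step. The electron-rich, doubly ortho-substituted ketone A3 is likely to have an unreactive lowest triplet state and an ortho-methoxyl that competes as hydrogen donor. Benzyl protection and reduction of hindered esters add steps.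
- Comparison: the alternative is superior in bond-forming efficiency but inferior at the decisive C1 centre, which the chosen plan forms directly as the trans methine.

Alternative 3: The cut dismantles ring A at C4a–C5 and C8–C8a. A zerovalent palladium catalyst such as Pd(PPh3)4 would couple the cyclohexenylstannane A6 with the chlorocyclobutenone A7 (C4a–C5). On warming, four-electron ring opening to a dienylketene, 6π-electrocyclisation (C8–C8a) and tautomerisation would give the phenol A8.
- In its favour: ring A is built with full regiocontrol. The guaiacyl ring and all three stereocentres are in place beforehand and never face a carbocation, so neither the para/meta question of the arylation nor elimination at C1/C2 can arise. On these two points it is the better plan, and the conditions are neutral.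
- Against it here: the ketene carbon becomes C8, so the free hydroxyl appears at C8 and the methoxyls at C6 and C7, whereas 21 needs OH at C7. The plan would need a cyclobutenone with a removable group at the carbon that becomes C7 and an O-methylation at C8. All three contiguous stereocentres, the aryl group and a regiodefined vinylstannane must first be assembled in A6, itself a multi-step target with an allylic, benzylic C1. Stoichiometric organotin and a multi-step cyclobutenone add cost.
- Comparison: in step economy the alternative is much the longer. It is mechanistically safer at the arene-forming stage but shifts all stereochemical work into an unsolved precursor, while the chosen plan uses the innate nucleophilicity of both arenes.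

Key step: step 11

## Assumptions and corrections

- Assumption: tetralin numbering is used throughout (C1 aryl-bearing methine, C2/C3 hydroxymethyl-bearing carbons, C4 benzylic CH2, ring A = C4a–C8a), and 7 is used as its commercial 60 wt% aqueous solution.
- Check of structures: the aldehyde centres are (2R,3R), syn in the zigzag drawing of the C1–C4 chain, and map without inversion onto the 2,3-trans (2R,3R) centres of 21 (1S,2R,3R). No change of connectivity or configuration is needed.
- Correction to the precursor design: a free C7 phenol cannot stay free while the two primary alcohols are esterified. The precursor is therefore the tris-pivalate 16. The extra aryl ester also removes ring A's phenol as a nucleophile and is cleaved in the same final reduction. Skeleton, aldehyde and the two bonds formed are unchanged. The aldehyde is released from its acetal only just before use.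
- Correction to alternative 3: its annulation places OH at C8 and OMe at C6/C7, not the oxygen pattern of 21.

## Route

Step 1
Reactants: 1 syringaldehyde
Product: 2 4-formyl-2,6-dimethoxyphenyl pivalate
Conditions: PivCl, Et3N, DMAP (cat.), CH2Cl2, 0 °C → rt
Reagents that add atoms: pivaloyl chloride, CC(C)(C)C(=O)Cl
Why: DMAP-catalysed O-acylation of the phenol; the hindered aryl ester shields the oxidisable phenol through steps 2–7 and is the same group that the key-step precursor carries.

Step 2
Reactants: 2 4-formyl-2,6-dimethoxyphenyl pivalate; 3 (triphenylphosphoranylidene)acetaldehyde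
Product: 4 (E)-3-[3,5-dimethoxy-4-(pivaloyloxy)phenyl]prop-2-enal
Conditions: toluene, 90 °C
Reagents that add atoms: none
Why: Wittig olefination with a stabilised formyl ylide, which should give the (E)-enal; near-equimolar ylide limits a second homologation of the product.

Step 3
Reactants: 4 (E)-3-[3,5-dimethoxy-4-(pivaloyloxy)phenyl]prop-2-enal
Product: 5 3-[3,5-dimethoxy-4-(pivaloyloxy)phenyl]propanal
Conditions: H2 (1 atm), Pd/C, EtOAc, rt, stopped after one equivalent of H2
Reagents that add atoms: none
Why: Heterogeneous catalytic hydrogenation; the conjugated C=C is reduced well before the aldehyde over Pd, and the aryl ester is inert to hydrogenolysis.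

Step 4
Reactants: 6 nitromethane; 7 2,2-dimethoxyacetaldehyde
Product: 8 rac-1,1-dimethoxy-3-nitropropan-2-ol
Conditions: K2CO3 (cat.), excess 6, H2O/MeOH, 0 °C → rt
Reagents that add atoms: none
Why: Henry (nitroaldol) addition of the nitronate to the non-enolisable aldehyde; the carbinol centre is lost in the next step, so the racemate is sufficient.

Step 5
Reactants: 8 rac-1,1-dimethoxy-3-nitropropan-2-ol
Product: 9 (E)-3,3-dimethoxy-1-nitroprop-1-ene
Conditions: (CF3CO)2O, Et3N, CH2Cl2, −10 °C
Reagents that add atoms: none
Why: O-Trifluoroacetylation followed by E1cB elimination through the nitronate; the conjugated (E)-nitroalkene is the stable isomer and the acetal is untouched under basic conditions.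

Step 6
Reactants: 5 3-[3,5-dimethoxy-4-(pivaloyloxy)phenyl]propanal; 9 (E)-3,3-dimethoxy-1-nitroprop-1-ene
Product: 11 (2R,3R)-2-[3,5-dimethoxy-4-(pivaloyloxy)benzyl]-4,4-dimethoxy-3-(nitromethyl)butan-1-ol, via nitroaldehyde 10 (not isolated)
Conditions: (S)-α,α-diphenylprolinol trimethylsilyl ether (10 mol%), 4-nitrophenol (10 mol%), toluene, 0 °C → rt; then NaBH4, MeOH, 0 °C
Reagents that add atoms: none
Why: Enamine-catalysed asymmetric Michael addition: the (E)-enamine of 5 is shielded on one face by the diphenyl(silyloxy)methyl group and meets the nitroalkene in an acyclic synclinal arrangement, which by the established sense of induction of this catalyst class should give the syn (2R,3R) adduct 10 and so set C3 and C2 of 21. Reduction in the same flask removes the epimerisable α-formyl centre before isolation.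

Step 7
Reactants: 11 (2R,3R)-2-[3,5-dimethoxy-4-(pivaloyloxy)benzyl]-4,4-dimethoxy-3-(nitromethyl)butan-1-ol
Product: 13 (3S,4R)-3-(dimethoxymethyl)-4-[3,5-dimethoxy-4-(pivaloyloxy)benzyl]dihydrofuran-2(3H)-one, via hydroxy acid 12 (not isolated)
Conditions: NaNO2, AcOH, DMSO, 35 °C; lactonisation on mildly acidic work-up
Reagents that add atoms: sodium nitrite, [Na+].[O-]N=O
Why: Nef-type oxidation of the primary nitro group to the carboxylic acid (nitrosation to a nitrolic acid, nitrile oxide, then hydrolysis), and the γ-hydroxy acid 12 closes to the γ-lactone. The trans lactone is the thermodynamic isomer, so the centre next to the carbonyl is secure, and the weakly acidic non-aqueous medium should spare the acetal and the aryl ester.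

Step 8
Reactants: 13 (3S,4R)-3-(dimethoxymethyl)-4-[3,5-dimethoxy-4-(pivaloyloxy)benzyl]dihydrofuran-2(3H)-one
Product: 14 (2R,3R)-2-(dimethoxymethyl)-3-(4-hydroxy-3,5-dimethoxybenzyl)butane-1,4-diol
Conditions: LiAlH4, THF, 0 °C → rt; aq. KNaC4H4O6 work-up
Reagents that add atoms: none
Why: Hydride reduction of the lactone to the 1,4-diol without touching either stereocentre or the acetal; loss of the aryl pivalate at the same time costs nothing because step 9 esterifies all three hydroxyls.

Step 9
Reactants: 14 (2R,3R)-2-(dimethoxymethyl)-3-(4-hydroxy-3,5-dimethoxybenzyl)butane-1,4-diol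
Product: 15 (2R,3R)-2-(dimethoxymethyl)-3-[3,5-dimethoxy-4-(pivaloyloxy)benzyl]butane-1,4-diyl bis(pivalate)
Conditions: PivCl (excess), pyridine, DMAP (cat.), CH2Cl2, 0 → 40 °C
Reagents that add atoms: pivaloyl chloride, CC(C)(C)C(=O)Cl
Why: Exhaustive DMAP-catalysed acylation; the esters block both side-chain oxygens (no lactol or cyclic ether in steps 10 and 11) and the ring-A phenol, and all three fall in one final operation.

Step 10
Reactants: 15 (2R,3R)-2-(dimethoxymethyl)-3-[3,5-dimethoxy-4-(pivaloyloxy)benzyl]butane-1,4-diyl bis(pivalate)
Product: 16 (2R,3R)-4-[3,5-dimethoxy-4-(pivaloyloxy)phenyl]-2,3-bis(pivaloyloxymethyl)butanal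
Conditions: TFA–H2O–CHCl3 (1:1:4), 0 °C, short contact; crude product used at once
Reagents that add atoms: water, O
Why: Acid-catalysed hydrolysis of the dimethyl acetal; no free hydroxyl is left to trap the aldehyde, and low temperature with immediate use limits enolisation at C2 and loss of pivalic acid.

Step 11
Reactants: 16 (2R,3R)-4-[3,5-dimethoxy-4-(pivaloyloxy)phenyl]-2,3-bis(pivaloyloxymethyl)butanal; 17 guaiacol
Product: 20 (1S,2R,3R)-1-(4-hydroxy-3-methoxyphenyl)-6,8-dimethoxy-7-(pivaloyloxy)-2,3-bis(pivaloyloxymethyl)-1,2,3,4-tetrahydronaphthalene, via benzylic alcohol 18 (not isolated), via benzylic cation 19 (not isolated)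
Conditions: 17 (5 equiv), BF3·OEt2 (1.5 equiv), CH2Cl2, −40 → 0 °C
Reagents that add atoms: none
Why: BF3 activates the aldehyde of 16 and the ring-A carbon ortho to the side chain (para to one methoxyl, ortho to the other) attacks it, forming C1–C8a in a Friedel–Crafts hydroxyalkylation to give 18; this closure of ring B is 6-exo-trig at the carbonyl (C=O exocyclic, the C4a=C8a arene bond inside the new ring), and since the two ortho carbons are symmetry-equivalent only one regioisomer can arise. The BF3-bound benzylic oxygen of 18 then departs to give cation 19, stabilised by the C8 (ortho) and C6 (para) methoxyls, and 17 captures it through the carbon para to its hydroxyl, forming the C1–aryl bond. The closest known reaction type is the acid-promoted tandem cyclisation/arylation of 4-arylbutanals with electron-rich arenes to 1-aryltetralins. The intramolecular event should come first because the ring carbon is doubly alkoxy-activated and tethered for six-membered closure, whereas 17 offers a singly activated position at bimolecular concentration. The only new stereocentre, C1, is controlled by the adjacent C2 centre: 17 should approach 19 on the face opposite the C2 pivaloyloxymethyl group, and reversible participation of that ester carbonyl (a cis-fused dioxanylium ion opened with inversion) would point the same way, so the aryl group ends trans to C2 (1S). Para-to-hydroxyl selectivity rests on OH being the stronger para-directing group of 17 and on the bulk of the secondary cation, which disfavours ortho attack, while O-alkylation of 17 is reversible under acid and drains to C-arylation. The pivalates keep the side-chain oxygens from closing an ether onto C1, the C7 ester removes the ring-A phenol as a competing nucleophile, and the excess of 17 suppresses attack by C5 of a second molecule. C2 and C3 stay intact provided the cation is trapped faster than it loses the C2 proton, which low temperature and the excess of 17 are meant to ensure.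

Step 12
Reactants: 20 (1S,2R,3R)-1-(4-hydroxy-3-methoxyphenyl)-6,8-dimethoxy-7-(pivaloyloxy)-2,3-bis(pivaloyloxymethyl)-1,2,3,4-tetrahydronaphthalene
Product: 21 (+)-8-methoxyisolariciresinol, (1S,2R,3R)-1-(4-hydroxy-3-methoxyphenyl)-2,3-bis(hydroxymethyl)-6,8-dimethoxy-1,2,3,4-tetrahydronaphthalen-7-ol
Conditions: LiAlH4 (excess), THF, 0 °C → rt; aq. KNaC4H4O6 work-up
Reagents that add atoms: none
Why: Reductive cleavage of all three pivalates (two alkyl, one aryl) by hydride; the conditions involve no carbanion at the doubly benzylic C1–H and no oxidant, so the three stereocentres and the phenols should be delivered intact.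

## Compound list

1 | syringaldehyde (4-hydroxy-3,5-dimethoxybenzaldehyde) | COc1cc(C=O)cc(OC)c1O | starting material
2 | 4-formyl-2,6-dimethoxyphenyl pivalate | COc1cc(C=O)cc(OC)c1OC(=O)C(C)(C)C | intermediate
3 | (triphenylphosphoranylidene)acetaldehyde | O=CC=P(c1ccccc1)(c1ccccc1)c1ccccc1 | starting material
4 | (E)-3-[3,5-dimethoxy-4-(pivaloyloxy)phenyl]prop-2-enal | COc1cc(/C=C/C=O)cc(OC)c1OC(=O)C(C)(C)C | intermediate
5 | 3-[3,5-dimethoxy-4-(pivaloyloxy)phenyl]propanal | COc1cc(CCC=O)cc(OC)c1OC(=O)C(C)(C)C | intermediate
6 | nitromethane | C[N+](=O)[O-] | starting material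
7 | 2,2-dimethoxyacetaldehyde | COC(OC)C=O | starting material
8 | rac-1,1-dimethoxy-3-nitropropan-2-ol | COC(OC)C(O)C[N+](=O)[O-] | intermediate
9 | (E)-3,3-dimethoxy-1-nitroprop-1-ene | COC(OC)/C=C/[N+](=O)[O-] | intermediate
10 | (2R,3R)-2-[3,5-dimethoxy-4-(pivaloyloxy)benzyl]-4,4-dimethoxy-3-(nitromethyl)butanal (syn) | COC(OC)[C@@H](C[N+](=O)[O-])[C@H](C=O)Cc1cc(OC)c(OC(=O)C(C)(C)C)c(OC)c1 | intermediate (not isolated)
11 | (2R,3R)-2-[3,5-dimethoxy-4-(pivaloyloxy)benzyl]-4,4-dimethoxy-3-(nitromethyl)butan-1-ol | COC(OC)[C@@H](C[N+](=O)[O-])[C@H](CO)Cc1cc(OC)c(OC(=O)C(C)(C)C)c(OC)c1 | intermediate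
12 | (2S,3R)-2-(dimethoxymethyl)-3-(hydroxymethyl)-4-[3,5-dimethoxy-4-(pivaloyloxy)phenyl]butanoic acid | COC(OC)[C@@H](C(=O)O)[C@H](CO)Cc1cc(OC)c(OC(=O)C(C)(C)C)c(OC)c1 | intermediate (not isolated)
13 | (3S,4R)-3-(dimethoxymethyl)-4-[3,5-dimethoxy-4-(pivaloyloxy)benzyl]dihydrofuran-2(3H)-one (trans lactone) | COC(OC)[C@H]1C(=O)OC[C@@H]1Cc1cc(OC)c(OC(=O)C(C)(C)C)c(OC)c1 | intermediate
14 | (2R,3R)-2-(dimethoxymethyl)-3-(4-hydroxy-3,5-dimethoxybenzyl)butane-1,4-diol | COC(OC)[C@@H](CO)[C@H](CO)Cc1cc(OC)c(O)c(OC)c1 | intermediate
15 | (2R,3R)-2-(dimethoxymethyl)-3-[3,5-dimethoxy-4-(pivaloyloxy)benzyl]butane-1,4-diyl bis(pivalate) | COC(OC)[C@@H](COC(=O)C(C)(C)C)[C@H](COC(=O)C(C)(C)C)Cc1cc(OC)c(OC(=O)C(C)(C)C)c(OC)c1 | intermediate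
16 | (2R,3R)-4-[3,5-dimethoxy-4-(pivaloyloxy)phenyl]-2,3-bis(pivaloyloxymethyl)butanal (syn; key-step precursor) | O=C[C@@H](COC(=O)C(C)(C)C)[C@H](COC(=O)C(C)(C)C)Cc1cc(OC)c(OC(=O)C(C)(C)C)c(OC)c1 | intermediate
17 | guaiacol (2-methoxyphenol) | COc1ccccc1O | starting material
18 | 1-hydroxy-6,8-dimethoxy-7-(pivaloyloxy)-2,3-bis(pivaloyloxymethyl)tetralin, C2/C3 trans as in 16, C1 epimers | OC1c2c(cc(OC)c(OC(=O)C(C)(C)C)c2OC)C[C@@H](COC(=O)C(C)(C)C)[C@@H]1COC(=O)C(C)(C)C | intermediate (not isolated)
19 | C1 benzylic cation of 18 (tetralin-1-ylium, C2/C3 trans) | [CH+]1c2c(cc(OC)c(OC(=O)C(C)(C)C)c2OC)C[C@@H](COC(=O)C(C)(C)C)[C@@H]1COC(=O)C(C)(C)C | intermediate (not isolated)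
20 | (1S,2R,3R)-1-(4-hydroxy-3-methoxyphenyl)-6,8-dimethoxy-7-(pivaloyloxy)-2,3-bis(pivaloyloxymethyl)-1,2,3,4-tetrahydronaphthalene (tris-pivalate of 21; key-step product) | COc1cc([C@H]2c3c(cc(OC)c(OC(=O)C(C)(C)C)c3OC)C[C@@H](COC(=O)C(C)(C)C)[C@@H]2COC(=O)C(C)(C)C)ccc1O | intermediate
21 | (+)-8-methoxyisolariciresinol, (1S,2R,3R) | COc1cc([C@H]2c3c(cc(OC)c(O)c3OC)C[C@@H](CO)[C@@H]2CO)ccc1O | target

## Step count and least certain steps

Total step count: 12. Longest linear sequence: 10 steps (steps 1–3 and 6–12, from 1 to 21). The nitroalkene branch (steps 4 and 5) joins at step 6.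

Step 11 (key step). The most likely failures are three. Regiocontrol in the attack of 17 may be lost, with attack through the carbon para to the methoxyl, if coordination of BF3 weakens the hydroxyl as donor. Facial selectivity at C1 may be poor. Cation 19 may lose the C2 proton, which would erase the C2 centre. The fallback sets out from 16 and returns at 20 by inverting the order of the two bond formations. The Grignard reagent (4-benzyloxy-3-methoxyphenyl)magnesium bromide F1, made from commercial 1-(benzyloxy)-4-bromo-2-methoxybenzene and Mg, would add to the aldehyde of 16 in THF at −78 °C, where the pivalates are inert. This gives the secondary benzylic alcohol F2 as C1 epimers. TFA or BF3·OEt2 in CH2Cl2 would ionise F2 to the guaiacyl-stabilised cation, and ring A would close onto it (C1–C8a) through a chair-like arrangement with the aryl group equatorial, giving the trans O-benzyl ether F3. Hydrogenolysis (H2, Pd/C, EtOAc) then gives 20. The guaiacyl regiochemistry is fixed by the aryl bromide, and the cyclisation of such diaryl carbinols is the classical entry to 1-aryltetralins.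

Step 10. The liberated β-acyloxy aldehyde may enolise under acid (epimerisation at C2), may lose pivalic acid by β-elimination, or may cyclise prematurely. The fallback sets out from 15 and returns at 20 without ever freeing the aldehyde. Acetal 15 and 17 would be treated with TMSOTf or BF3·OEt2 in CH2Cl2 at −40 °C. The oxocarbenium ion would cyclise to the 1-methoxytetralin F4, which ionises to 19 and is arylated as in step 11. This acetal variant of the same tandem arylation also removes one step.

Step 7. The acetal may be hydrolysed in the acidic nitrosating medium, the oxidation may stall at the nitrolic acid or oxime stage, or the electron-rich ring may be nitrosated. The fallback sets out from 11 and returns at 15. KOtBu in THF at −78 °C would form the nitronate, and ozone at −78 °C followed by Me2S would cleave it to the aldehyde, which closes on the neighbouring hydroxymethyl group as the trans lactol F5 (anomers). NaBH4 in MeOH would give the diol F6, in which the aryl pivalate is still in place. PivCl/pyridine/DMAP then esterifies the two primary alcohols to give 15, bypassing 13 and 14 with no change in step count.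

Step 6. Diastereo- or enantioselectivity may be eroded with the acetal-bearing nitroalkene, 5 may self-condense through its enamine, or 10 may epimerise before reduction. The fallback sets out from 5 and returns at 13, using auxiliary control for the first centre and substrate control for the second.
- NaClO2/NaH2PO4/2-methylbut-2-ene would oxidise 5 to the propanoic acid F7.
- Mixed-anhydride coupling (PivCl, Et3N, LiCl) with (S)-4-benzyloxazolidin-2-one would give the imide F8.
- NaN(SiMe3)2 and tert-butyl bromoacetate at −78 °C would give the alkylated imide F9, the electrophile entering anti to the auxiliary benzyl group.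
- NaBH4 in THF–H2O would remove the auxiliary reductively to give the hydroxy ester F10.
- Catalytic TsOH would close F10 to the (R)-lactone F11.
- LiN(iPr)2/Me3SiCl would give the silyl ketene acetal F12, which adds to HC(OMe)3 under TMSOTf catalysis anti to the C4 substituent, giving the trans lactone 13.

## Further compounds

F1 | step 11 | (4-benzyloxy-3-methoxyphenyl)magnesium bromide | COc1cc([Mg]Br)ccc1OCc1ccccc1
F2 | step 11 | (2R,3R)-1-(4-benzyloxy-3-methoxyphenyl)-4-[3,5-dimethoxy-4-(pivaloyloxy)phenyl]-2,3-bis(pivaloyloxymethyl)butan-1-ol, C1 epimers | COc1cc(C(O)[C@@H](COC(=O)C(C)(C)C)[C@H](COC(=O)C(C)(C)C)Cc2cc(OC)c(OC(=O)C(C)(C)C)c(OC)c2)ccc1OCc1ccccc1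
F3 | step 11 | O-benzyl ether of 20 at the guaiacyl hydroxyl, (1S,2R,3R) | COc1cc([C@H]2c3c(cc(OC)c(OC(=O)C(C)(C)C)c3OC)C[C@@H](COC(=O)C(C)(C)C)[C@@H]2COC(=O)C(C)(C)C)ccc1OCc1ccccc1
F4 | step 10 | 1,6,8-trimethoxy-7-(pivaloyloxy)-2,3-bis(pivaloyloxymethyl)tetralin, C2/C3 trans, C1 epimers | COC1c2c(cc(OC)c(OC(=O)C(C)(C)C)c2OC)C[C@@H](COC(=O)C(C)(C)C)[C@@H]1COC(=O)C(C)(C)C
F5 | step 7 | trans-3-(dimethoxymethyl)-4-[3,5-dimethoxy-4-(pivaloyloxy)benzyl]tetrahydrofuran-2-ol, anomers | COC(OC)[C@H]1C(O)OC[C@@H]1Cc1cc(OC)c(OC(=O)C(C)(C)C)c(OC)c1
F6 | step 7 | (2R,3R)-2-(dimethoxymethyl)-3-[3,5-dimethoxy-4-(pivaloyloxy)benzyl]butane-1,4-diol | COC(OC)[C@@H](CO)[C@H](CO)Cc1cc(OC)c(OC(=O)C(C)(C)C)c(OC)c1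
F7 | step 6 | 3-[3,5-dimethoxy-4-(pivaloyloxy)phenyl]propanoic acid | COc1cc(CCC(=O)O)cc(OC)c1OC(=O)C(C)(C)C
F8 | step 6 | (S)-4-benzyl-3-{3-[3,5-dimethoxy-4-(pivaloyloxy)phenyl]propanoyl}oxazolidin-2-one | O=C1OC[C@H](Cc2ccccc2)N1C(=O)CCc1cc(OC)c(OC(=O)C(C)(C)C)c(OC)c1
F9 | step 6 | tert-butyl (3R)-3-[3,5-dimethoxy-4-(pivaloyloxy)benzyl]-4-[(S)-4-benzyl-2-oxooxazolidin-3-yl]-4-oxobutanoate | O=C1OC[C@H](Cc2ccccc2)N1C(=O)[C@@H](CC(=O)OC(C)(C)C)Cc1cc(OC)c(OC(=O)C(C)(C)C)c(OC)c1
F10 | step 6 | tert-butyl (3R)-4-[3,5-dimethoxy-4-(pivaloyloxy)phenyl]-3-(hydroxymethyl)butanoate | OC[C@@H](CC(=O)OC(C)(C)C)Cc1cc(OC)c(OC(=O)C(C)(C)C)c(OC)c1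
F11 | step 6 | (R)-4-[3,5-dimethoxy-4-(pivaloyloxy)benzyl]dihydrofuran-2(3H)-one | O=C1OC[C@H](Cc2cc(OC)c(OC(=O)C(C)(C)C)c(OC)c2)C1
F12 | step 6 | (R)-3-[3,5-dimethoxy-4-(pivaloyloxy)benzyl]-5-(trimethylsilyloxy)-2,3-dihydrofuran | C[Si](C)(C)OC1=C[C@@H](Cc2cc(OC)c(OC(=O)C(C)(C)C)c(OC)c2)CO1
A1 | alternative 1 | mixed sinapate/ferulate diester of the threo-1,2-diphenylethane-1,2-diyl tether (the SMILES of A1 and A2 omit the hand of the tether) | COc1cc(/C=C/C(=O)OC(c2ccccc2)C(c2ccccc2)OC(=O)/C=C/c2ccc(O)c(OC)c2)cc(OC)c1O
A2 | alternative 1 | tethered trans-1-aryl-1,2-dihydronaphthalene-2,3-dicarboxylate (eight-membered dilactone, C3=C4) | COc1cc([C@H]2c3c(cc(OC)c(O)c3OC)C=C3C(=O)OC(c4ccccc4)C(c4ccccc4)OC(=O)[C@H]23)ccc1O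
A3 | alternative 2 | (4-benzyloxy-3-methoxyphenyl)(3-benzyloxy-2,4-dimethoxy-6-methylphenyl)methanone | COc1cc(C(=O)c2c(C)cc(OC)c(OCc3ccccc3)c2OC)ccc1OCc1ccccc1
A4 | alternative 2 | dimenthyl fumarate (one antipode; the SMILES of A4 and A5 omit the menthyl configuration) | O=C(/C=C/C(=O)OC1CC(C)CCC1C(C)C)OC1CC(C)CCC1C(C)C
A5 | alternative 2 | 1-hydroxy-1-aryltetralin trans-2,3-dimenthyl diester, hydroxyl cis to the C2 ester | COc1cc([C@@]2(O)c3c(cc(OC)c(OCc4ccccc4)c3OC)C[C@@H](C(=O)OC5CC(C)CCC5C(C)C)[C@@H]2C(=O)OC5CC(C)CCC5C(C)C)ccc1OCc1ccccc1
A6 | alternative 3 | tributyl[3-(4-benzyloxy-3-methoxyphenyl)-4,5-bis(benzyloxymethyl)cyclohex-1-en-1-yl]stannane, all-trans, configured as C1–C3 of 21 | COc1cc([C@H]2C=C([Sn](CCCC)(CCCC)CCCC)C[C@@H](COCc3ccccc3)[C@@H]2COCc2ccccc2)ccc1OCc1ccccc1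
A7 | alternative 3 | 4-chloro-2,3-dimethoxycyclobut-2-en-1-one | COC1=C(OC)C(Cl)C1=O
A8 | alternative 3 | 8-hydroxy-6,7-dimethoxy-1-aryltetralin with benzyl-protected side chains and guaiacyl oxygen | COc1cc([C@H]2c3c(cc(OC)c(OC)c3O)C[C@@H](COCc4ccccc4)[C@@H]2COCc2ccccc2)ccc1OCc1ccccc1
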